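**Retrosynthetic overview**
1. The target comes from acid deprotection of a protected chromanone–chromone, which comes from dehydrogenation of a bis(chroman-4-one). Only unit B has a C2′–H, so only it can become the chromone; the quaternary unit A stays a chromanone.
2. Both C4 ketones are carried as 1,3-dithianes. Both pyran rings are closed in one double O-arylation (alkoxide onto aryl fluoride), so the C2–O bond is never broken.
3. Key disconnection, C3–C4 and C3′–C4′ at once: two equivalents of one 2-aryl-2-lithio-1,3-dithiane (acyl anion) attack both CH2 termini of (R)-2-methyl-1,2:4,5-diepoxypentane. This builds the whole carbon skeleton in one operation.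
4. The diepoxide comes from methallyl alcohol (Sharpless epoxidation sets the only stereocentre, then vinyl Grignard, then epoxidation). The aryl dithiane comes from 1-(3,5-difluorophenyl)propan-2-one (ketal, SNAr, bromination, dithianylation).
5. Ring order: the benzene rings are bought, the two dihydropyran rings are formed together, and the chromone ring is made last by oxidation.

Assumption: the stereocentre in the SMILES reads as (R) (O1 > C3 > CH2-chromone > CH3), and 1-(3,5-difluorophenyl)propan-2-one is taken as a catalogue compound.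
Abbreviation: Ar = 4-tert-butoxy-2-fluoro-6-[(2-methyl-1,3-dioxolan-2-yl)methyl]phenyl.

**Step 1**
Reactants: 1 2-methylprop-2-en-1-ol (methallyl alcohol)
Product: 3 [(2R)-2-methyloxiran-2-yl]methyl 4-methylbenzenesulfonate, via (S)-2-methylglycidol 2 (not isolated)
Conditions: Ti(OiPr)4 (5 mol %), L-(+)-diisopropyl tartrate (6 mol %), cumene hydroperoxide, 4 Å MS, CH2Cl2, −20 °C; P(OMe)3; then TsCl, Et3N, DMAP (cat.), −10 °C
Reagents that add atoms: cumene hydroperoxide CC(C)(OO)c1ccccc1; 4-toluenesulfonyl chloride Cc1ccc(cc1)S(=O)(=O)Cl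
Why: Sharpless asymmetric epoxidation with the L-(+)-tartrate sets the only stereocentre of the synthesis (S in 2, about 94% ee; called R in 3 only because the CIP ranking changes), and in situ tosylation avoids isolating the water-soluble epoxy alcohol.

**Step 2**
Reactants: 3 [(2R)-2-methyloxiran-2-yl]methyl 4-methylbenzenesulfonate; 4 vinylmagnesium bromide
Product: 5 (2R)-2-hydroxy-2-methylpent-4-en-1-yl 4-methylbenzenesulfonate
Conditions: CuI (10 mol %), THF, −40 to −20 °C; H2O quench
Reagents that add atoms: none
Why: Copper-catalysed Grignard opening of the epoxide (SN2 at the unsubstituted oxirane carbon) outruns attack at the neopentyl-type tosylate, and no bond to the quaternary carbon is touched, so its configuration is retained.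

**Step 3**
Reactants: 5 (2R)-2-hydroxy-2-methylpent-4-en-1-yl 4-methylbenzenesulfonate
Product: 6 (2R)-2-hydroxy-2-methyl-3-(oxiran-2-yl)propyl 4-methylbenzenesulfonate (about 1:1 epimers at the oxirane CH)
Conditions: mCPBA, CH2Cl2, 0 °C to rt
Reagents that add atoms: 3-chloroperoxybenzoic acid O=C(OO)c1cccc(Cl)c1
Why: Prilezhaev epoxidation of the only alkene gives a non-volatile latent diepoxide, and the unselective new centre is harmless because that carbon becomes sp2 (C2′ of the chromone) in step 11.

**Step 4**
Reactants: 7 1-(3,5-difluorophenyl)propan-2-one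
Product: 8 2-[(3,5-difluorophenyl)methyl]-2-methyl-1,3-dioxolane
Conditions: ethylene glycol, TsOH·H2O (2 mol %), toluene, Dean–Stark, reflux
Reagents that add atoms: ethylene glycol OCCO
Why: Acid-catalysed ketalisation with azeotropic water removal masks the future acetonyl ketone against the alkoxide, organolithium and hydride reagents of steps 5 to 9.

**Step 5**
Reactants: 8 2-[(3,5-difluorophenyl)methyl]-2-methyl-1,3-dioxolane
Product: 9 2-[(3-tert-butoxy-5-fluorophenyl)methyl]-2-methyl-1,3-dioxolane
Conditions: KOtBu (1.3 equiv), NMP, 80 °C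
Reagents that add atoms: potassium tert-butoxide CC(C)(C)[O-].[K+]
Why: SNAr displaces one of two equivalent, mutually meta-activating fluorides and stops at the mono-ether because the new donor deactivates the ring, and the bulky acid-labile tert-butyl ether later shields the neighbouring ring C–H from lithiation.

**Step 6**
Reactants: 9 2-[(3-tert-butoxy-5-fluorophenyl)methyl]-2-methyl-1,3-dioxolane
Product: 10 2-[(2-bromo-5-tert-butoxy-3-fluorophenyl)methyl]-2-methyl-1,3-dioxolane
Conditions: NBS (1.05 equiv), MeCN, 0 °C to rt, dark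
Reagents that add atoms: N-bromosuccinimide O=C1CCC(=O)N1Br
Why: Electrophilic aromatic bromination in a polar solvent goes para to the alkoxy donor (also ortho to F and to the alkyl group), because both positions ortho to oxygen are screened by the tert-butyl group.

**Step 7**
Reactants: 10 2-[(2-bromo-5-tert-butoxy-3-fluorophenyl)methyl]-2-methyl-1,3-dioxolane; 11 1,3-dithiane
Product: 15 2-Ar-1,3-dithiane, via 2-chloro-1,3-dithiane 12 (not isolated), via aryllithium 13 (not isolated), via arylmagnesium bromide 14 (not isolated)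
Conditions: flask A: 11, NCS, toluene, 10 °C; flask B: 10, n-BuLi, THF, −78 °C, then MgBr2·OEt2; add A to B, −78 to 0 °C
Reagents that add atoms: none
Why: Bromine–lithium exchange, transmetalation and Grignard substitution on the α-chlorosulfide 12 (a formyl cation equivalent) install the dithiane without acid, so ketal and tert-butyl ether survive, and the low temperature keeps the ortho-fluoroaryl metal from losing fluoride.

**Step 8 (key step)**
Reactants: 15 2-Ar-1,3-dithiane (two equivalents incorporated; 2.4 used); 6 (2R)-2-hydroxy-2-methyl-3-(oxiran-2-yl)propyl 4-methylbenzenesulfonate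
Product: 18 (2R)-1,5-bis(2-Ar-1,3-dithian-2-yl)-2-methylpentane-2,4-diol (C4 epimers), via 2-lithio-2-aryl-1,3-dithiane 16 (not isolated), via (R)-2-methyl-1,2:4,5-diepoxypentane 17 (not isolated)
Conditions: 6, NaH, THF, 0 °C to rt (solution of 17); 15, n-BuLi (2.3 equiv), THF–DMPU (8:1), −78 to −30 °C; add 17, −78 °C to rt; H2O
Reagents that add atoms: none
Why: This is a two-directional Corey–Seebach umpolung in which the masked formyl carbon, natively an electrophile, attacks as an acyl anion the unsubstituted carbon of each epoxide (also natively electrophilic), as lithiated dithianes are known to do at both ends of the parent 1,2:4,5-diepoxypentane; both C3–C4 bonds form at once, and the quaternary C–O bond is untouched so the (R) centre is retained.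

**Step 9**
Reactants: 18 (2R)-1,5-bis(2-Ar-1,3-dithian-2-yl)-2-methylpentane-2,4-diol
Product: 19 (2R)-bis(spiro[chromane-4,2′-[1,3]dithiane]) in which C2 of unit A bears CH3 plus a CH2 link to C2′ of unit B (C2′ epimers)
Conditions: KH (3 equiv), 18-crown-6, THF–DMPU, 70 °C
Reagents that add atoms: none
Why: A double intramolecular SNAr (six-membered ring closure, helped by the gem-disubstitution on both sides) lets each alkoxide displace the ortho fluoride while C4 is still a dithiane, so retro-aldol and E1cB pathways do not exist, and the epoxide-derived oxygen becomes O1 with retention at C2.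

**Step 10**
Reactants: 19 (2R)-bis(spiro[chromane-4,2′-[1,3]dithiane])
Product: 20 (2R)-bis(chroman-4-one) carrying 7-OtBu plus 5-CH2-(2-methyl-1,3-dioxolan-2-yl) on each arene (C2′ epimers)
Conditions: MeI (excess), CaCO3, MeCN–H2O (9:1), 45 °C
Reagents that add atoms: water O
Why: Alkylative dithiane hydrolysis (S-methylation, then ionisation to a thionium ion stabilised by the ortho and para oxygens, then capture by water) runs at buffered neutral pH, so ketals, tert-butyl ethers and the base-sensitive C2 centre are untouched.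

**Step 11**
Reactants: 20 (2R)-bis(chroman-4-one)
Product: 21 (2R)-7-tert-butoxy-2-methyl-2-[(7-tert-butoxy-4-oxo-4H-chromen-2-yl)methyl]chroman-4-one bearing the dioxolane-masked acetonyl group at C5 of each unit
Conditions: IBX (3 equiv), DMSO, 70 °C
Reagents that add atoms: none
Why: IBX dehydrogenation of a ketone to its enone needs a β-hydrogen, which only unit B has (C2′–H), so both C2′ epimers converge on the chromone while the quaternary unit A cannot react and keeps its configuration.

**Step 12**
Reactants: 21 protected chromanone–chromone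
Product: 22 target, (2R)-7-hydroxy-2-{[7-hydroxy-4-oxo-5-(2-oxopropyl)-4H-chromen-2-yl]methyl}-2-methyl-5-(2-oxopropyl)chroman-4-one
Conditions: TFA–H2O–CH2Cl2 (5:1:5), 0 °C to rt
Reagents that add atoms: water O
Why: One acidolysis cleaves both aryl tert-butyl ethers and hydrolyses both dioxolanes, and the ring O1–C2 ether survives because its cation would sit β to a ketone, so no base ever meets the finished chromanone and C2 cannot racemise by retro-oxa-Michael opening.

**Compound list**
1 | 2-methylprop-2-en-1-ol | CC(=C)CO | starting material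
2 | [(2S)-2-methyloxiran-2-yl]methanol | C[C@]1(CO)CO1 | intermediate
3 | [(2R)-2-methyloxiran-2-yl]methyl 4-methylbenzenesulfonate | C[C@]1(COS(=O)(=O)c2ccc(C)cc2)CO1 | intermediate
4 | vinylmagnesium bromide | C=C[Mg]Br | starting material
5 | (2R)-2-hydroxy-2-methylpent-4-en-1-yl 4-methylbenzenesulfonate | C[C@@](O)(CC=C)COS(=O)(=O)c1ccc(C)cc1 | intermediate
6 | (2R)-2-hydroxy-2-methyl-3-(oxiran-2-yl)propyl 4-methylbenzenesulfonate, oxirane CH epimers | C[C@@](O)(CC1CO1)COS(=O)(=O)c1ccc(C)cc1 | intermediate
7 | 1-(3,5-difluorophenyl)propan-2-one | CC(=O)Cc1cc(F)cc(F)c1 | starting material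
8 | 2-[(3,5-difluorophenyl)methyl]-2-methyl-1,3-dioxolane | CC1(Cc2cc(F)cc(F)c2)OCCO1 | intermediate
9 | 2-[(3-tert-butoxy-5-fluorophenyl)methyl]-2-methyl-1,3-dioxolane | CC1(Cc2cc(F)cc(OC(C)(C)C)c2)OCCO1 | intermediate
10 | 2-[(2-bromo-5-tert-butoxy-3-fluorophenyl)methyl]-2-methyl-1,3-dioxolane | CC1(Cc2cc(OC(C)(C)C)cc(F)c2Br)OCCO1 | intermediate
11 | 1,3-dithiane | C1CSCSC1 | starting material
12 | 2-chloro-1,3-dithiane | ClC1SCCCS1 | intermediate
13 | Ar–Li | [Li]c1c(F)cc(OC(C)(C)C)cc1CC1(C)OCCO1 | intermediate
14 | Ar–MgBr | Br[Mg]c1c(F)cc(OC(C)(C)C)cc1CC1(C)OCCO1 | intermediate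
15 | 2-{4-tert-butoxy-2-fluoro-6-[(2-methyl-1,3-dioxolan-2-yl)methyl]phenyl}-1,3-dithiane | CC1(Cc2cc(OC(C)(C)C)cc(F)c2C2SCCCS2)OCCO1 | intermediate
16 | 2-lithio derivative of 15 | [Li]C1(SCCCS1)c1c(F)cc(OC(C)(C)C)cc1CC1(C)OCCO1 | intermediate
17 | (2R)-2-methyl-2-(oxiran-2-ylmethyl)oxirane, epimers at the monosubstituted oxirane | C[C@@]1(CC2CO2)CO1 | intermediate
18 | (2R)-1,5-bis(2-Ar-1,3-dithian-2-yl)-2-methylpentane-2,4-diol, C4 epimers | C[C@@](O)(CC(O)CC1(SCCCS1)c1c(F)cc(OC(C)(C)C)cc1CC1(C)OCCO1)CC1(SCCCS1)c1c(F)cc(OC(C)(C)C)cc1CC1(C)OCCO1 | intermediate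
19 | (2R)-bis(spiro[chromane-4,2′-[1,3]dithiane]), C2′ epimers | C[C@@]1(CC2CC3(SCCCS3)c3c(CC4(C)OCCO4)cc(OC(C)(C)C)cc3O2)CC2(SCCCS2)c2c(CC3(C)OCCO3)cc(OC(C)(C)C)cc2O1 | intermediate
20 | (2R)-bis(chroman-4-one), C2′ epimers | C[C@@]1(CC2CC(=O)c3c(CC4(C)OCCO4)cc(OC(C)(C)C)cc3O2)CC(=O)c2c(CC3(C)OCCO3)cc(OC(C)(C)C)cc2O1 | intermediate
21 | (2R)-protected chromanone–chromone | C[C@@]1(Cc2cc(=O)c3c(CC4(C)OCCO4)cc(OC(C)(C)C)cc3o2)CC(=O)c2c(CC3(C)OCCO3)cc(OC(C)(C)C)cc2O1 | intermediate
22 | CNP0319595.1, (2R) | CC(=O)Cc1cc(O)cc2c1C(=O)C[C@@](C)(Cc1cc(=O)c3c(CC(C)=O)cc(O)cc3o1)O2 | target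

**Step count**
- Total steps: 12.
- Longest linear sequence: 9 (7 → 8 → 9 → 10 → 15 → 18 → 19 → 20 → 21 → 22).
- The diepoxide branch has 3 steps before the union.

**Steps most likely to fail**

*Step 8.*
- Why it may fail: the carbanion 16 is tertiary and flanked by two ortho substituents. It may open only the monosubstituted epoxide, or n-BuLi may lithiate the ring next to fluorine.
- Fallback: it sets out from 17 (made from 6 as in step 8) and returns at 20. It keeps the umpolung on an unhindered carbon and makes the aryl–C4 bonds by polar addition instead.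
- Sequence:
  - 2-Lithio-1,3-dithiane (from 11 and n-BuLi) opens both termini of 17 to give the bis(dithianyl) diol F1.
  - TESOTf and 2,6-lutidine give the bis(triethylsilyl) ether F2.
  - MeI and CaCO3 in aqueous MeCN give the dialdehyde F3.
  - Two equivalents of aryllithium 13 (from 10, −78 °C) add to give the bis(benzylic alcohol) F4.
  - TBAF gives the tetraol F5.
  - KH in THF–DMPU closes both ethers to the bis(chroman-4-ol) F6.
  - Dess–Martin periodinane oxidises both carbinols to 20.

*Step 9.*
- Why it may fail: the fluoroarenes carry no conjugating acceptor. At the temperature needed, a Grob-type loss of thiolate from the γ-oxido dithiane could compete.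
- Fallback: it sets out from 18 and returns at 19. It replaces addition–elimination by an elimination–addition ring closure run cold.
- Sequence: LDA (6 equiv) in THF, −78 to 0 °C, first forms the alkoxides and then lithiates the ring C–H between F and OtBu. Loss of LiF gives the 3-alkoxyaryne F7 (drawn with both rings dehydro). Each tethered alkoxide adds to the aryne carbon distal to OtBu, which is the six-membered closure and puts the aryl anion next to oxygen. The quench then delivers 19.

*Step 11.*
- Why it may fail: IBX may be sluggish on this hindered, electron-rich ketone, or may attack the benzylic CH2 groups.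
- Fallback: it sets out from 20 and returns at 21. It goes through a preformed enol derivative.
- Sequence: LiHMDS with TMSCl present (in situ quench) in THF at −78 °C gives the bis(trimethylsilyl enol ether) F8. Pd(OAc)2 in MeCN at rt (Saegusa–Ito oxidation) turns the enol silane of unit B into the chromone by β-hydride elimination. The enol silane of unit A has no β-hydrogen and is returned to the ketone by the mildly acidic work-up.

**Further compounds**
F1 | step 8 | (2R)-1,5-bis(1,3-dithian-2-yl)-2-methylpentane-2,4-diol, C4 epimers | C[C@@](O)(CC(O)CC1SCCCS1)CC1SCCCS1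
F2 | step 8 | bis(triethylsilyl) ether of F1 | C[C@@](O[Si](CC)(CC)CC)(CC(O[Si](CC)(CC)CC)CC1SCCCS1)CC1SCCCS1
F3 | step 8 | (3R)-3-methyl-3,5-bis(triethylsilyloxy)heptanedial, C5 epimers | C[C@@](O[Si](CC)(CC)CC)(CC(O[Si](CC)(CC)CC)CC=O)CC=O
F4 | step 8 | 1,7-di-Ar-3-methyl-3,5-bis(triethylsilyloxy)heptane-1,7-diol, quaternary centre as in 18, other centres mixed | C[C@@](O[Si](CC)(CC)CC)(CC(O[Si](CC)(CC)CC)CC(O)c1c(F)cc(OC(C)(C)C)cc1CC1(C)OCCO1)CC(O)c1c(F)cc(OC(C)(C)C)cc1CC1(C)OCCO1
F5 | step 8 | 1,7-di-Ar-3-methylheptane-1,3,5,7-tetraol, quaternary centre as in 18, other centres mixed | C[C@@](O)(CC(O)CC(O)c1c(F)cc(OC(C)(C)C)cc1CC1(C)OCCO1)CC(O)c1c(F)cc(OC(C)(C)C)cc1CC1(C)OCCO1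
F6 | step 8 | bis(chroman-4-ol) corresponding to 20, quaternary centre as in 20, other centres mixed | C[C@@]1(CC2CC(O)c3c(CC4(C)OCCO4)cc(OC(C)(C)C)cc3O2)CC(O)c2c(CC3(C)OCCO3)cc(OC(C)(C)C)cc2O1
F7 | step 9 | aryne from 18 by loss of HF, drawn with both rings dehydro, transient | C[C@@](O)(CC(O)CC1(SCCCS1)C1=C(CC2(C)OCCO2)C=C(OC(C)(C)C)C#C1)CC1(SCCCS1)C1=C(CC2(C)OCCO2)C=C(OC(C)(C)C)C#C1
F8 | step 11 | bis(trimethylsilyl enol ether) of 20 | C[C@@]1(CC2C=C(O[Si](C)(C)C)c3c(CC4(C)OCCO4)cc(OC(C)(C)C)cc3O2)C=C(O[Si](C)(C)C)c2c(CC3(C)OCCO3)cc(OC(C)(C)C)cc2O1
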